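**Plan**
- Locants are germacrane positions of the target: ring C1–C10 (C1=C10 E, C2=O, C3=C4 Z, C5–OH, C6–O of the lactone, C7, C8–O-angelate, C9H2), lactone carbons C11–C13, methyls C14 (on C10) and C15 (on C4).
- Retrosynthesis cuts the C8 ester, the lactone (C12–O, C11=C13, C7–C11) and the C2 carbonyl oxygen, then cuts C8–C9 while re-forming C1–C6 (retro-oxy-Cope).
- The enabling feature is the 5-en-1-one unit C6(O)–C7–C8–C9–C10=C1 inside the ten-membered ring; reconnecting C1–C6 gives a cyclohexene whose atoms C1–C6, C15 and the isopropenyl group (C10, C9, C14) are the carvone skeleton.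
- Forward: (R)-carvone → C6 ketone → 1,2-addition of an (E)-silylvinyl group → anionic oxy-Cope ring expansion to the ten-membered ring with enolate alkylation → γ-lactone → α-methylene → C2 ketone → C8–OH → angelate.
- Stereochemistry: the carvone centre (C1) is relayed to C8 through the chair transition state (silicon later replaced by oxygen with retention); the chair gives E-C1=C10 and the ring origin gives Z-C3=C4; C5 by hydroxyl-directed reduction, C7 by enolate alkylation, C6 by chelation-controlled reduction.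

Key step: step 12

**Route**

Step 1
Reactants: 1 (R)-(−)-carvone
Product: 2 (1S,6S)-3-methyl-2-oxo-6-(prop-1-en-2-yl)cyclohex-3-en-1-yl acetate
Conditions: Mn(OAc)3·2H2O, benzene, reflux
Reagents that add atoms: manganese triacetate, CC(=O)[O-].CC(=O)[O-].CC(=O)[O-].[Mn+3]
Why: α′-Acetoxylation of enones with manganese triacetate goes through the manganese enolate at the future C6 and should deliver acetate mainly trans to the isopropenyl group; the minor cis isomer is removed, and this centre becomes sp2 again in step 5.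

Step 2
Reactants: 2 (1S,6S)-3-methyl-2-oxo-6-(prop-1-en-2-yl)cyclohex-3-en-1-yl acetate
Product: 3 (1S,2S,6S)-2-hydroxy-3-methyl-6-(prop-1-en-2-yl)cyclohex-3-en-1-yl acetate
Conditions: NaBH4, CeCl3·7H2O, MeOH, −78 °C
Reagents that add atoms: none
Why: Luche 1,2-reduction with axial hydride delivery should give the pseudo-equatorial alcohol cis to isopropenyl; it only masks this carbonyl (future C5) while C6 is oxidised, and is corrected in steps 9 and 10.

Step 3
Reactants: 3 (1S,2S,6S)-2-hydroxy-3-methyl-6-(prop-1-en-2-yl)cyclohex-3-en-1-yl acetate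
Product: 4 (1S,2S,6S)-3-methyl-6-(prop-1-en-2-yl)-2-(triethylsilyloxy)cyclohex-3-en-1-yl acetate
Conditions: Et3SiCl, imidazole, CH2Cl2, 0 °C
Reagents that add atoms: chlorotriethylsilane, CC[Si](Cl)(CC)CC
Why: Standard silylation of the secondary allylic alcohol.

Step 4
Reactants: 4 (1S,2S,6S)-3-methyl-6-(prop-1-en-2-yl)-2-(triethylsilyloxy)cyclohex-3-en-1-yl acetate
Product: 5 (1S,2S,6S)-3-methyl-6-(prop-1-en-2-yl)-2-(triethylsilyloxy)cyclohex-3-en-1-ol
Conditions: K2CO3 (cat.), MeOH, 0 °C
Reagents that add atoms: none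
Why: Zemplén-type transesterification removes the acetate while the secondary triethylsilyl ether survives brief exposure to methanolic carbonate.

Step 5
Reactants: 5 (1S,2S,6S)-3-methyl-6-(prop-1-en-2-yl)-2-(triethylsilyloxy)cyclohex-3-en-1-ol
Product: 6 (2S,6S)-3-methyl-6-(prop-1-en-2-yl)-2-(triethylsilyloxy)cyclohex-3-en-1-one
Conditions: Dess–Martin periodinane, NaHCO3, CH2Cl2, 0 °C; used at once
Reagents that add atoms: none
Why: Dess–Martin oxidation is non-basic, so the α-silyloxy β,γ-unsaturated ketone should neither epimerise at its two α-centres nor move its double bond into conjugation.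

Step 6
Reactants: 7 ethynyl(dimethyl)phenylsilane
Product: 9 (E)-(2-bromoethenyl)(dimethyl)phenylsilane, via alkenylzirconocene chloride 8 (not isolated)
Conditions: Cp2Zr(H)Cl, THF, 20 °C; then N-bromosuccinimide, 0 °C
Reagents that add atoms: N-bromosuccinimide, O=C1CCC(=O)N1Br
Why: Hydrozirconation is a syn addition that places zirconium on the terminal carbon, and bromodezirconation retains the geometry, so the E-bromide should result.

Step 7
Reactants: 6 (2S,6S)-3-methyl-6-(prop-1-en-2-yl)-2-(triethylsilyloxy)cyclohex-3-en-1-one; 9 (E)-(2-bromoethenyl)(dimethyl)phenylsilane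
Product: 12 (1S,2S,6S)-1-[(E)-2-(dimethylphenylsilyl)ethenyl]-3-methyl-6-(prop-1-en-2-yl)-2-(triethylsilyloxy)cyclohex-3-en-1-ol, via alkenyllithium 10 (not isolated), via alkenylcerium dichloride 11 (not isolated)
Conditions: 9, t-BuLi (2 equiv), Et2O, −78 °C; CeCl3, THF, −78 °C; then 6, −78 °C; aq. NH4Cl
Reagents that add atoms: none
Why: Bromine–lithium exchange and transmetalation give a weakly basic organocerium reagent that should add to the enolisable ketone from the equatorial direction, as organometallics do with 2-substituted cyclohexanones, placing the alkenyl group trans to both flanking equatorial substituents (tertiary OH axial, cis to isopropenyl).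

Step 8
Reactants: 12 (1S,2S,6S)-1-[(E)-2-(dimethylphenylsilyl)ethenyl]-3-methyl-6-(prop-1-en-2-yl)-2-(triethylsilyloxy)cyclohex-3-en-1-ol
Product: 13 (1S,2S,6S)-1-[(E)-2-(dimethylphenylsilyl)ethenyl]-3-methyl-6-(prop-1-en-2-yl)cyclohex-3-ene-1,2-diol
Conditions: PPTS, MeOH, 0 °C
Reagents that add atoms: none
Why: Mild acid methanolysis cleaves the secondary triethylsilyl ether without ionising the tertiary allylic alcohol.

Step 9
Reactants: 13 (1S,2S,6S)-1-[(E)-2-(dimethylphenylsilyl)ethenyl]-3-methyl-6-(prop-1-en-2-yl)cyclohex-3-ene-1,2-diol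
Product: 14 (5S,6S)-6-[(E)-2-(dimethylphenylsilyl)ethenyl]-6-hydroxy-2-methyl-5-(prop-1-en-2-yl)cyclohex-2-en-1-one
Conditions: Dess–Martin periodinane, NaHCO3, CH2Cl2, 0 °C
Reagents that add atoms: none
Why: Only the secondary allylic alcohol can be oxidised, which regenerates the enone carbonyl next to the now fixed tertiary carbinol.

Step 10
Reactants: 14 (5S,6S)-6-[(E)-2-(dimethylphenylsilyl)ethenyl]-6-hydroxy-2-methyl-5-(prop-1-en-2-yl)cyclohex-2-en-1-one
Product: 15 (1S,2R,6S)-1-[(E)-2-(dimethylphenylsilyl)ethenyl]-3-methyl-6-(prop-1-en-2-yl)cyclohex-3-ene-1,2-diol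
Conditions: Me4NBH(OAc)3, AcOH/MeCN, −30 °C
Reagents that add atoms: none
Why: Hydroxyl-directed triacetoxyborohydride reduction delivers hydride to the carbonyl face syn to the tertiary hydroxyl, so the new carbinol (C5, R) should be trans to it, which is the anti diol the target needs.

Step 11
Reactants: 15 (1S,2R,6S)-1-[(E)-2-(dimethylphenylsilyl)ethenyl]-3-methyl-6-(prop-1-en-2-yl)cyclohex-3-ene-1,2-diol
Product: 16 (1S,2R,6S)-1-[(E)-2-(dimethylphenylsilyl)ethenyl]-2-(methoxymethoxy)-3-methyl-6-(prop-1-en-2-yl)cyclohex-3-en-1-ol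
Conditions: MeOCH2Cl, i-Pr2NEt, CH2Cl2, 0 to 20 °C
Reagents that add atoms: chloromethyl methyl ether, COCCl
Why: The secondary hydroxyl is alkylated selectively over the hindered tertiary one, and the methoxymethyl ether later serves as the chelating group in step 13.

Step 12
Reactants: 16 (1S,2R,6S)-1-[(E)-2-(dimethylphenylsilyl)ethenyl]-2-(methoxymethoxy)-3-methyl-6-(prop-1-en-2-yl)cyclohex-3-en-1-ol
Product: 19 ring-expanded keto ester (6-oxo; 5R-methoxymethoxy; 7-CH2CO2Me; 8S-dimethylphenylsilyl; 1(10)E; 3Z), via potassium alkoxide 17 (not isolated), via potassium enolate 18 (not isolated)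
Conditions: KN(SiMe3)2, 18-crown-6, THF, 0 to 25 °C; then BrCH2CO2Me, −78 °C
Reagents that add atoms: methyl bromoacetate, COC(=O)CBr
Why: Alkoxide 17 contains the 1,5-diene C9=C10–C1–C6–C7=C8 and should undergo the anionic oxy-Cope [3,3]-sigmatropic rearrangement, forming C8–C9 while C1–C6 breaks, so the ten-membered ring closes by a four-atom ring expansion through a six-membered chair transition state and not by an end-to-end macrocyclisation; the closest known reaction type is the anionic oxy-Cope expansion of trans-1,2-dialkenylcyclohexanols to (E)-cyclodec-5-enones with trapping of the enolate. The trans-diequatorial isopropenyl and silylvinyl groups allow a chair in which both ring bonds (C1–C2 and C6–C5) are pseudo-equatorial, so the new C1=C10 bond is E, while C3=C4 stays Z because it was the cyclohexene double bond. The carvone stereocentre C1 is exchanged for C8: with the E-vinylsilane the silyl group is pseudo-equatorial in that chair, which fixes the face of C8 that bonds to C9 and gives the 8S silane. Regiodefined enolate 18 (C6=C7) is alkylated on its peripheral face, opposite the transannular C1=C10 unit, which sets C7. The step needs chair over boat and rearrangement through the exocyclic isopropenyl group and not the ring alkene, both favoured by the trans relationship; the E geometry also keeps silicon out of reach of the alkoxide. It further needs C-alkylation before any enolate equilibration toward C5, which the absence of a proton source and the reactive bromoacetate at −78 °C should secure.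

Step 13
Reactants: 19 ring-expanded keto ester
Product: 21 trans-fused saturated γ-lactone (6S-O; 7-CH2 of the lactone; 8S-silyl; 5R-methoxymethoxy), via hydroxy ester 20 (not isolated)
Conditions: Zn(BH4)2, Et2O, −30 °C; then PPTS, toluene, 50 °C
Reagents that add atoms: none
Why: Zinc bridges the C6 carbonyl and the C5 methoxymethyl ether, and chelation-controlled hydride delivery to α-alkoxy ketones gives the anti 1,2-dioxygen pattern (6S); the γ-hydroxy ester then lactonises to the trans-fused ring.

Step 14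
Reactants: 21 trans-fused saturated γ-lactone
Product: 24 α-methylene lactone (8S-silyl; 5R-methoxymethoxy), via Mannich base 22 (not isolated), via ammonium iodide 23 (not isolated)
Conditions: LiN(i-Pr)2, THF, −78 °C; CH2=NMe2+ I−, −78 to 20 °C; then MeI, MeOH; then NaHCO3 (aq), CH2Cl2
Reagents that add atoms: N,N-dimethylmethyleneiminium iodide, C=[N+](C)C.[I-]
Why: Aminomethylation of the lactone enolate, quaternisation and β-elimination is the standard α-methylenation of γ-lactones; no ketone or ester competes at this stage.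

Step 15
Reactants: 24 α-methylene lactone
Product: 25 cross-conjugated dienone (2-oxo; 8S-silyl; 5R-methoxymethoxy)
Conditions: CrO3, 3,5-dimethylpyrazole, CH2Cl2, −20 °C
Reagents that add atoms: chromium trioxide, O=[Cr](=O)=O
Why: Allylic oxidation with the chromium trioxide–dimethylpyrazole complex should take the doubly allylic C2 methylene, the weakest C–H bond and the only site that leads to a cross-conjugated dienone, leaving both ring alkene geometries in place.

Step 16
Reactants: 25 cross-conjugated dienone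
Product: 26 C8 alcohol (8S-hydroxy; 5R-methoxymethoxy)
Conditions: KBr, AcOOH, NaOAc, AcOH, 20 °C
Reagents that add atoms: peracetic acid, CC(=O)OO
Why: Fleming–Tamao oxidation (ipso-bromodesilylation of the phenyl group, then peracid-induced carbon-to-oxygen shift) replaces silicon by hydroxyl with retention at C8; every alkene is electron-poor by now and should survive the electrophilic medium.

Step 17
Reactants: 26 C8 alcohol; 27 angelic acid
Product: 29 5-O-methoxymethyl ether of the target, via mixed anhydride 28 (not isolated)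
Conditions: 27, 2,4,6-trichlorobenzoyl chloride, Et3N, toluene, 20 °C; then 26, 50 °C
Reagents that add atoms: none
Why: Yamaguchi-type mixed-anhydride esterification without a nucleophilic catalyst acylates the alcohol with retention at C8 and avoids angelate-to-tiglate isomerisation.

Step 18
Reactants: 29 5-O-methoxymethyl ether of the target
Product: 31 target CNP0230565.9, via bromomethyl ether 30 (not isolated)
Conditions: Me2BBr, CH2Cl2, −78 °C; then NaHCO3 (aq), THF
Reagents that add atoms: none
Why: Dimethylboron bromide cleaves methoxymethyl acetals at low temperature through the bromomethyl ether, which hydrolyses on work-up; the ester, lactone and dienone should be untouched.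

**Compound list**
1 | (R)-(−)-carvone | CC1=CC[C@@H](C(C)=C)CC1=O | starting material
2 | (1S,6S)-3-methyl-2-oxo-6-(prop-1-en-2-yl)cyclohex-3-en-1-yl acetate | CC1=CC[C@@H](C(C)=C)[C@H](OC(C)=O)C1=O | intermediate
3 | (1S,2S,6S)-2-hydroxy-3-methyl-6-(prop-1-en-2-yl)cyclohex-3-en-1-yl acetate | CC1=CC[C@@H](C(C)=C)[C@H](OC(C)=O)[C@H]1O | intermediate
4 | (1S,2S,6S)-3-methyl-6-(prop-1-en-2-yl)-2-(triethylsilyloxy)cyclohex-3-en-1-yl acetate | CC1=CC[C@@H](C(C)=C)[C@H](OC(C)=O)[C@H]1O[Si](CC)(CC)CC | intermediate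
5 | (1S,2S,6S)-3-methyl-6-(prop-1-en-2-yl)-2-(triethylsilyloxy)cyclohex-3-en-1-ol | CC1=CC[C@@H](C(C)=C)[C@H](O)[C@H]1O[Si](CC)(CC)CC | intermediate
6 | (2S,6S)-3-methyl-6-(prop-1-en-2-yl)-2-(triethylsilyloxy)cyclohex-3-en-1-one | CC1=CC[C@@H](C(C)=C)C(=O)[C@H]1O[Si](CC)(CC)CC | intermediate
7 | ethynyl(dimethyl)phenylsilane | C#C[Si](C)(C)c1ccccc1 | starting material
8 | (E)-[2-(dimethylphenylsilyl)ethenyl]zirconocene chloride | Cl[Zr](/C=C/[Si](C)(C)c1ccccc1)(C1C=CC=C1)C1C=CC=C1 | intermediate
9 | (E)-(2-bromoethenyl)(dimethyl)phenylsilane | Br/C=C/[Si](C)(C)c1ccccc1 | intermediate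
10 | (E)-[2-(dimethylphenylsilyl)ethenyl]lithium | [Li]/C=C/[Si](C)(C)c1ccccc1 | intermediate
11 | (E)-[2-(dimethylphenylsilyl)ethenyl]cerium dichloride | Cl[Ce](Cl)/C=C/[Si](C)(C)c1ccccc1 | intermediate
12 | (1S,2S,6S)-1-[(E)-2-(dimethylphenylsilyl)ethenyl]-3-methyl-6-(prop-1-en-2-yl)-2-(triethylsilyloxy)cyclohex-3-en-1-ol | CC1=CC[C@@H](C(C)=C)[C@](O)(/C=C/[Si](C)(C)c2ccccc2)[C@H]1O[Si](CC)(CC)CC | intermediate
13 | (1S,2S,6S)-1-[(E)-2-(dimethylphenylsilyl)ethenyl]-3-methyl-6-(prop-1-en-2-yl)cyclohex-3-ene-1,2-diol | CC1=CC[C@@H](C(C)=C)[C@](O)(/C=C/[Si](C)(C)c2ccccc2)[C@H]1O | intermediate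
14 | (5S,6S)-6-[(E)-2-(dimethylphenylsilyl)ethenyl]-6-hydroxy-2-methyl-5-(prop-1-en-2-yl)cyclohex-2-en-1-one | CC1=CC[C@@H](C(C)=C)[C@](O)(/C=C/[Si](C)(C)c2ccccc2)C1=O | intermediate
15 | (1S,2R,6S)-1-[(E)-2-(dimethylphenylsilyl)ethenyl]-3-methyl-6-(prop-1-en-2-yl)cyclohex-3-ene-1,2-diol | CC1=CC[C@@H](C(C)=C)[C@](O)(/C=C/[Si](C)(C)c2ccccc2)[C@@H]1O | intermediate
16 | (1S,2R,6S)-1-[(E)-2-(dimethylphenylsilyl)ethenyl]-2-(methoxymethoxy)-3-methyl-6-(prop-1-en-2-yl)cyclohex-3-en-1-ol | CC1=CC[C@@H](C(C)=C)[C@](O)(/C=C/[Si](C)(C)c2ccccc2)[C@@H]1OCOC | intermediate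
17 | potassium alkoxide of 16 | CC1=CC[C@@H](C(C)=C)[C@]([O-])(/C=C/[Si](C)(C)c2ccccc2)[C@@H]1OCOC.[K+] | intermediate
18 | ten-membered potassium enolate (C6=C7; 8S-silyl; 1(10)E; 3Z) | [K+].[O-]/C1=C\[C@@H]([Si](C)(C)c2ccccc2)C/C(C)=C/C/C=C(/C)[C@H]1OCOC | intermediate
19 | ring-expanded keto ester (6-oxo; 5R-methoxymethoxy; 7-CH2CO2Me; 8S-dimethylphenylsilyl; 1(10)E; 3Z) | O=C1[C@H](CC(=O)OC)[C@@H]([Si](C)(C)c2ccccc2)C/C(C)=C/C/C=C(/C)[C@H]1OCOC | intermediate
20 | 6S-hydroxy ester | O[C@H]1[C@H](CC(=O)OC)[C@@H]([Si](C)(C)c2ccccc2)C/C(C)=C/C/C=C(/C)[C@H]1OCOC | intermediate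
21 | trans-fused saturated γ-lactone (8S-silyl; 5R-methoxymethoxy) | C1C(=O)O[C@H]2[C@H]1[C@@H]([Si](C)(C)c3ccccc3)C/C(C)=C/C/C=C(/C)[C@H]2OCOC | intermediate
22 | α-(dimethylaminomethyl) lactone | CN(C)CC1C(=O)O[C@H]2[C@H]1[C@@H]([Si](C)(C)c3ccccc3)C/C(C)=C/C/C=C(/C)[C@H]2OCOC | intermediate
23 | α-(trimethylammoniomethyl) lactone iodide | C[N+](C)(C)CC1C(=O)O[C@H]2[C@H]1[C@@H]([Si](C)(C)c3ccccc3)C/C(C)=C/C/C=C(/C)[C@H]2OCOC.[I-] | intermediate
24 | α-methylene lactone (8S-silyl; 5R-methoxymethoxy) | C=C1C(=O)O[C@H]2[C@H]1[C@@H]([Si](C)(C)c3ccccc3)C/C(C)=C/C/C=C(/C)[C@H]2OCOC | intermediate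
25 | cross-conjugated dienone (2-oxo; 8S-silyl; 5R-methoxymethoxy) | C=C1C(=O)O[C@H]2[C@H]1[C@@H]([Si](C)(C)c3ccccc3)C/C(C)=C/C(=O)/C=C(/C)[C@H]2OCOC | intermediate
26 | C8 alcohol (8S-hydroxy; 5R-methoxymethoxy) | C=C1C(=O)O[C@H]2[C@H]1[C@@H](O)C/C(C)=C/C(=O)/C=C(/C)[C@H]2OCOC | intermediate
27 | angelic acid, (Z)-2-methylbut-2-enoic acid | C/C=C(/C)C(=O)O | starting material
28 | angelic 2,4,6-trichlorobenzoic anhydride | C/C=C(/C)C(=O)OC(=O)c1c(Cl)cc(Cl)cc1Cl | intermediate
29 | 5-O-methoxymethyl ether of the target | C=C1C(=O)O[C@H]2[C@H]1[C@@H](OC(=O)/C(C)=C\C)C/C(C)=C/C(=O)/C=C(/C)[C@H]2OCOC | intermediate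
30 | 5-O-bromomethyl ether of the target | C=C1C(=O)O[C@H]2[C@H]1[C@@H](OC(=O)/C(C)=C\C)C/C(C)=C/C(=O)/C=C(/C)[C@H]2OCBr | intermediate
31 | CNP0230565.9 | C=C1C(=O)O[C@H]2[C@H]1[C@@H](OC(=O)/C(C)=C\C)C/C(C)=C/C(=O)/C=C(/C)[C@H]2O | target

**Count and risks**
Total step count: 18. Longest linear sequence: 17 (steps 1 to 5 and 7 to 18; step 6 prepares the vinyl bromide).

Step 12 (key step). The rearrangement itself is well precedented; the weak point is the in-flask alkylation. Proton exchange between enolate 18 and already formed ketone 19, or sluggish C-alkylation, would cause over-alkylation, drift of the enolate toward the doubly activated C5 position, and loss of the C5 and C7 configurations. The fallback sets out from 16 and returns at 19. The ring expansion is run as before, but enolate 18 is silylated with Me3SiCl at −78 °C to the trimethylsilyl enol ether F1, which is isolated. MeLi (THF, −78 °C) then regenerates the regiodefined lithium enolate F2 without any proton source, and alkylation with methyl iodoacetate in THF/DMPU gives 19.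

Step 15. The oxidant may attack competing allylic positions (C9, the C5 methine, the methyl groups) or over-oxidise the product. The fallback sets out from 24 and returns at 25. It separates C–O bond formation from the change of oxidation level: Rh2(C6H10NO)4 (dirhodium tetracaprolactamate) with t-BuOOH and K2CO3 in CH2Cl2 gives the bis-allylic tert-butyl peroxide F6, which is isolated. Kornblum–DeLaMare fragmentation with Et3N then gives dienone 25.

Step 13. Chelation control may be lost, so that hydride enters the other carbonyl face; the 6-epimeric alcohol would then close to a cis-fused lactone. The fallback sets out from 19 and returns at 21. The 6-epimeric hydroxy ester F3 is allowed to close to the cis-fused lactone F4, which LiOH (THF/H2O) opens to the hydroxy acid F5, acidified cold and used at once. Mitsunobu lactonisation (PPh3, diisopropyl azodicarboxylate, THF, 0 °C) then closes the ring with inversion at C6 to give the trans-fused lactone 21.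

Further compounds
F1 | step 12 | trimethylsilyl enol ether of the ring-expanded ketone (C6=C7) | C[Si](C)(C)O/C1=C\[C@@H]([Si](C)(C)c2ccccc2)C/C(C)=C/C/C=C(/C)[C@H]1OCOC
F2 | step 12 | lithium enolate (C6=C7) | [Li+].[O-]/C1=C\[C@@H]([Si](C)(C)c2ccccc2)C/C(C)=C/C/C=C(/C)[C@H]1OCOC
F3 | step 13 | 6-epimeric (6R) hydroxy ester | O[C@@H]1[C@H](CC(=O)OC)[C@@H]([Si](C)(C)c2ccccc2)C/C(C)=C/C/C=C(/C)[C@H]1OCOC
F4 | step 13 | cis-fused 6-epi lactone | C1C(=O)O[C@@H]2[C@H]1[C@@H]([Si](C)(C)c3ccccc3)C/C(C)=C/C/C=C(/C)[C@H]2OCOC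
F5 | step 13 | 6-epimeric (6R) hydroxy acid | O[C@@H]1[C@H](CC(=O)O)[C@@H]([Si](C)(C)c2ccccc2)C/C(C)=C/C/C=C(/C)[C@H]1OCOC
F6 | step 15 | C2 tert-butyl peroxide of 24 | C=C1C(=O)O[C@H]2[C@H]1[C@@H]([Si](C)(C)c3ccccc3)C/C(C)=C/C(OOC(C)(C)C)/C=C(/C)[C@H]2OCOC
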